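## Retrosynthetic overview

1. The target comes from its bis-silyl ether C8 phenol by O-methylation at C8 and desilylation.
2. The strategy rests on ring A (C4a, C5, C6, C7, C8, C8a), which has H on C5 and three contiguous oxygens on C6, C7 and C8. It is disconnected at C4a–C5 and C8–C8a into a ring B dienylstannane (tin on C4a, C4a=C8a alkene) and 4-chloro-2,3-dimethoxycyclobutenone.
3. The dienylstannane comes from the 2-triflyloxy-1,3-diene, this from the ring B enone (C4a=O, C3=C4), and this from a regiodefined silyl enol ether by Saegusa–Ito oxidation.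
4. Ring B comes from an amine-catalysed Diels–Alder reaction of (E)-3,4-dimethoxycinnamaldehyde with a 2-silyloxydiene; this sets C1 and C2 (trans) and the absolute configuration.
5. Ring order: ring B first (cycloaddition), ring A last (benzannulation); the dimethoxyphenyl ring is bought in.

Key step: step 10

Remarks on the chemistry:
- Ring B atoms are called by the target numbering throughout (C1 aryl-bearing, C2, C3, C4, C4a, C8a).
- The epimer ratio at C3 in compounds 4–6 is left open, because C3 becomes sp2 in step 5.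
- Tin carries methyl groups, because hexamethylditin stannylates alkenyl triflates cleanly.
- Step 2 needs bond formation on the re face of the aryl-bearing carbon. The (2S,5S) imidazolidinone is known to expose the si face of cinnamaldehyde iminium ions, so the (2R,5R) catalyst is chosen.

## Route

Step 1
Reactants: 1 methyl (2E)-4-oxopent-2-enoate
Product: 2 methyl (2E)-4-[(tert-butyldimethylsilyl)oxy]penta-2,4-dienoate
Conditions: TBSOTf, Et3N, CH2Cl2, 0 °C
Reagents that add atoms: tert-butyldimethylsilyl trifluoromethanesulfonate, CC(C)(C)[Si](C)(C)OS(=O)(=O)C(F)(F)F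
Why: Soft enolization of the methyl ketone (silyl enol ether formation) can only occur on the methyl side and should give the 2-silyloxydiene with the E-enoate untouched.

Step 2
Reactants: 2 methyl (2E)-4-[(tert-butyldimethylsilyl)oxy]penta-2,4-dienoate; 3 (2E)-3-(3,4-dimethoxyphenyl)prop-2-enal
Product: 4 methyl (5R,6S)-3-[(tert-butyldimethylsilyl)oxy]-5-(3,4-dimethoxyphenyl)-6-formylcyclohex-2-ene-1-carboxylate (both epimers at the ester carbon)
Conditions: (2R,5R)-5-benzyl-2-tert-butyl-3-methylimidazolidin-4-one (20 mol%), CF3CO2H (20 mol%), CH2Cl2, −20 °C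
Reagents that add atoms: none
Why: Iminium-catalysed Diels–Alder reaction (probably asynchronous, Mukaiyama–Michael addition then enamine ring closure) in which the nucleophilic CH2 terminus of the diene bonds to the aryl-bearing carbon on the face left open by the (2R,5R) catalyst, which sets C1; the E geometry of the enal places the formyl group on C2 trans to the aryl group, and the ester carbon C3 forms as an epimer mixture that is erased in step 5.

Step 3
Reactants: 4 methyl (5R,6S)-3-[(tert-butyldimethylsilyl)oxy]-5-(3,4-dimethoxyphenyl)-6-formylcyclohex-2-ene-1-carboxylate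
Product: 5 [(5R,6S)-3-[(tert-butyldimethylsilyl)oxy]-5-(3,4-dimethoxyphenyl)-6-(hydroxymethyl)cyclohex-2-en-1-yl]methanol
Conditions: LiAlH4, THF, −78 to 0 °C; aq. potassium sodium tartrate
Reagents that add atoms: none
Why: Hydride reduction of aldehyde and ester gives the two primary alcohols, while a TBS enol ether is inert to LiAlH4 and neither C1 nor C2 is touched at low temperature.

Step 4
Reactants: 5 [(5R,6S)-3-[(tert-butyldimethylsilyl)oxy]-5-(3,4-dimethoxyphenyl)-6-(hydroxymethyl)cyclohex-2-en-1-yl]methanol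
Product: 6 (5R,6S)-3-[(tert-butyldimethylsilyl)oxy]-1,6-bis{[(tert-butyldimethylsilyl)oxy]methyl}-5-(3,4-dimethoxyphenyl)cyclohex-2-ene
Conditions: TBSCl, imidazole, DMF, rt
Reagents that add atoms: tert-butyldimethylsilyl chloride, CC(C)(C)[Si](C)(C)Cl
Why: Standard silylation of two unhindered primary alcohols under conditions that leave the silyl enol ether intact.

Step 5
Reactants: 6 (5R,6S)-3-[(tert-butyldimethylsilyl)oxy]-1,6-bis{[(tert-butyldimethylsilyl)oxy]methyl}-5-(3,4-dimethoxyphenyl)cyclohex-2-ene
Product: 7 (4S,5R)-3,4-bis{[(tert-butyldimethylsilyl)oxy]methyl}-5-(3,4-dimethoxyphenyl)cyclohex-2-en-1-one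
Conditions: Pd(OAc)2 (1.1 equiv), MeCN, 40 °C
Reagents that add atoms: none
Why: Saegusa–Ito oxidation, in which divalent palladium is delivered to C4 of the enol ether and syn β-hydride elimination can only take the single hydrogen on C3, so both C3 epimers should converge on the C3=C4 enone with C1 and C2 unchanged.

Step 6
Reactants: 7 (4S,5R)-3,4-bis{[(tert-butyldimethylsilyl)oxy]methyl}-5-(3,4-dimethoxyphenyl)cyclohex-2-en-1-one
Product: 9 (3S,4S)-4,5-bis{[(tert-butyldimethylsilyl)oxy]methyl}-3-(3,4-dimethoxyphenyl)cyclohexa-1,5-dien-1-yl trifluoromethanesulfonate, via lithium dienolate 8 (not isolated)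
Conditions: LiN(iPr)2, THF, −78 °C; then PhNTf2, −78 to 0 °C
Reagents that add atoms: N-phenylbis(trifluoromethanesulfonimide), O=S(=O)(N(c1ccccc1)S(=O)(=O)C(F)(F)F)C(F)(F)F
Why: Kinetic deprotonation of an enone with a lithium amide at −78 °C removes the α' hydrogen on C8a rather than a γ hydrogen, and O-triflation of the cross-conjugated enolate (enol triflate formation) gives the 2-triflyloxy-1,3-diene; C1 is never deprotonated and keeps its configuration.

Step 7
Reactants: 9 (3S,4S)-4,5-bis{[(tert-butyldimethylsilyl)oxy]methyl}-3-(3,4-dimethoxyphenyl)cyclohexa-1,5-dien-1-yl trifluoromethanesulfonate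
Product: 10 [(3S,4S)-4,5-bis{[(tert-butyldimethylsilyl)oxy]methyl}-3-(3,4-dimethoxyphenyl)cyclohexa-1,5-dien-1-yl]trimethylstannane
Conditions: Me3SnSnMe3, Pd(PPh3)4 (5 mol%), LiCl, THF, 60 °C
Reagents that add atoms: hexamethylditin, C[Sn](C)(C)[Sn](C)(C)C
Why: Zerovalent-palladium-catalysed coupling of an alkenyl triflate with a ditin (Stille-type stannylation) should exchange OTf for SnMe3 at C4a without moving either double bond.

Step 8
Reactants: 11 3,4-dimethoxycyclobut-3-ene-1,2-dione (dimethyl squarate)
Product: 12 4-hydroxy-2,3-dimethoxycyclobut-2-en-1-one (racemic)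
Conditions: LiAlH(OtBu)3, THF, −78 °C
Reagents that add atoms: none
Why: The bulky alkoxyhydride adds once to one of the two equivalent carbonyl groups (1,2-reduction), and the vinylogous ester carbonyl that remains is much less electrophilic; the new carbinol centre is racemic and ends as an aromatic carbon.

Step 9
Reactants: 12 4-hydroxy-2,3-dimethoxycyclobut-2-en-1-one
Product: 13 4-chloro-2,3-dimethoxycyclobut-2-en-1-one (racemic)
Conditions: SOCl2, pyridine, Et2O, −20 to 0 °C
Reagents that add atoms: thionyl chloride, O=S(Cl)Cl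
Why: Chlorodehydroxylation of the allylic α-ketol through its chlorosulfite under non-aqueous conditions should give the chloride, which is filtered from the pyridinium salt and used at once because it ionizes easily.

Step 10
Reactants: 10 [(3S,4S)-4,5-bis{[(tert-butyldimethylsilyl)oxy]methyl}-3-(3,4-dimethoxyphenyl)cyclohexa-1,5-dien-1-yl]trimethylstannane; 13 4-chloro-2,3-dimethoxycyclobut-2-en-1-one
Product: 17 (1R,2S)-2,3-bis{[(tert-butyldimethylsilyl)oxy]methyl}-1-(3,4-dimethoxyphenyl)-6,7-dimethoxy-1,2-dihydronaphthalen-8-ol (target numbering), via dienylcyclobutenone 14 (not isolated), via dienylketene 15 (not isolated), via cyclohexadienone 16 (not isolated)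
Conditions: Pd2(dba)3 (2.5 mol%), tri(2-furyl)phosphine (10 mol%), dioxane, 50 °C, then 100 °C
Reagents that add atoms: none
Why: Zerovalent palladium inserts into the allylic, α-keto C–Cl bond of 13, the stannyl group of 10 transmetalates and reductive elimination at the unsubstituted cyclobutenyl terminus forms C4a–C5 in 14 (Stille coupling). On heating, strain-driven conrotatory 4π opening of 14 gives dienylketene 15; the opening is reversible, so the isomer with the ketene cis to the dienyl group is drained by a thermal disrotatory 6π electrocyclization that forms C8–C8a and closes ring A as cyclohexadienone 16. Enolization of 16 with loss of the C8a hydrogen gives phenol 17, in which C5 keeps the hydrogen of cyclobutenone C4 and C6, C7 and C8 carry the three oxygens. The closest known reaction type is the palladium-catalysed coupling of 4-chlorocyclobutenones with alkenylstannanes followed by thermal ring expansion to phenols. No lasting stereocenter is created, since cyclobutenone C4 and C8a end as aromatic carbons, and C1 and C2 take no part. The step needs closure onto C8a ahead of hydrogen shifts in the cyclohexadiene: the tin on C4a fixes the point of attachment, C4a=C8a is the only alkene in linear conjugation with the ketene, and the reactive ketene should close at 100 °C, below the range where such shifts set in.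

Step 11
Reactants: 17 (1R,2S)-2,3-bis{[(tert-butyldimethylsilyl)oxy]methyl}-1-(3,4-dimethoxyphenyl)-6,7-dimethoxy-1,2-dihydronaphthalen-8-ol
Product: 18 (1R,2S)-2,3-bis{[(tert-butyldimethylsilyl)oxy]methyl}-1-(3,4-dimethoxyphenyl)-6,7,8-trimethoxy-1,2-dihydronaphthalene
Conditions: MeI, K2CO3, acetone, 50 °C
Reagents that add atoms: iodomethane, CI
Why: Williamson O-methylation of the only phenol; the silyl ethers and the C3=C4 styrene unit are inert to carbonate.

Step 12
Reactants: 18 (1R,2S)-2,3-bis{[(tert-butyldimethylsilyl)oxy]methyl}-1-(3,4-dimethoxyphenyl)-6,7,8-trimethoxy-1,2-dihydronaphthalene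
Product: 19 [(1R,2S)-1-(3,4-dimethoxyphenyl)-6,7,8-trimethoxy-1,2-dihydronaphthalene-2,3-diyl]dimethanol
Conditions: Bu4NF, THF, 0 °C to rt
Reagents that add atoms: none
Why: Fluoride-induced desilylation of both primary TBS ethers should release the diol without affecting the methyl ethers, the alkene or the two stereocenters.

## Compound list

1 | methyl (2E)-4-oxopent-2-enoate | CC(=O)/C=C/C(=O)OC | starting material
2 | methyl (2E)-4-[(tert-butyldimethylsilyl)oxy]penta-2,4-dienoate | C=C(O[Si](C)(C)C(C)(C)C)/C=C/C(=O)OC | intermediate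
3 | (2E)-3-(3,4-dimethoxyphenyl)prop-2-enal | COc1ccc(/C=C/C=O)cc1OC | starting material
4 | methyl (5R,6S)-3-[(tert-butyldimethylsilyl)oxy]-5-(3,4-dimethoxyphenyl)-6-formylcyclohex-2-ene-1-carboxylate, aryl and formyl trans, both epimers at the ester carbon | COc1ccc([C@@H]2CC(O[Si](C)(C)C(C)(C)C)=CC(C(=O)OC)[C@H]2C=O)cc1OC | intermediate
5 | [(5R,6S)-3-[(tert-butyldimethylsilyl)oxy]-5-(3,4-dimethoxyphenyl)-6-(hydroxymethyl)cyclohex-2-en-1-yl]methanol, both epimers at ring C1 | COc1ccc([C@@H]2CC(O[Si](C)(C)C(C)(C)C)=CC(CO)[C@H]2CO)cc1OC | intermediate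
6 | (5R,6S)-3-[(tert-butyldimethylsilyl)oxy]-1,6-bis{[(tert-butyldimethylsilyl)oxy]methyl}-5-(3,4-dimethoxyphenyl)cyclohex-2-ene, ring numbering as in 4, both epimers at ring C1 | COc1ccc([C@@H]2CC(O[Si](C)(C)C(C)(C)C)=CC(CO[Si](C)(C)C(C)(C)C)[C@H]2CO[Si](C)(C)C(C)(C)C)cc1OC | intermediate
7 | (4S,5R)-3,4-bis{[(tert-butyldimethylsilyl)oxy]methyl}-5-(3,4-dimethoxyphenyl)cyclohex-2-en-1-one | COc1ccc([C@@H]2CC(=O)C=C(CO[Si](C)(C)C(C)(C)C)[C@H]2CO[Si](C)(C)C(C)(C)C)cc1OC | intermediate
8 | lithium (3S,4S)-4,5-bis{[(tert-butyldimethylsilyl)oxy]methyl}-3-(3,4-dimethoxyphenyl)cyclohexa-1,5-dien-1-olate | COc1ccc([C@@H]2C=C(O[Li])C=C(CO[Si](C)(C)C(C)(C)C)[C@H]2CO[Si](C)(C)C(C)(C)C)cc1OC | intermediate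
9 | (3S,4S)-4,5-bis{[(tert-butyldimethylsilyl)oxy]methyl}-3-(3,4-dimethoxyphenyl)cyclohexa-1,5-dien-1-yl trifluoromethanesulfonate | COc1ccc([C@@H]2C=C(OS(=O)(=O)C(F)(F)F)C=C(CO[Si](C)(C)C(C)(C)C)[C@H]2CO[Si](C)(C)C(C)(C)C)cc1OC | intermediate
10 | [(3S,4S)-4,5-bis{[(tert-butyldimethylsilyl)oxy]methyl}-3-(3,4-dimethoxyphenyl)cyclohexa-1,5-dien-1-yl]trimethylstannane; same spatial arrangement at C1 and C2 as the target, aryl and silyloxymethyl trans | COc1ccc([C@@H]2C=C([Sn](C)(C)C)C=C(CO[Si](C)(C)C(C)(C)C)[C@H]2CO[Si](C)(C)C(C)(C)C)cc1OC | intermediate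
11 | 3,4-dimethoxycyclobut-3-ene-1,2-dione (dimethyl squarate) | COC1=C(OC)C(=O)C1=O | starting material
12 | 4-hydroxy-2,3-dimethoxycyclobut-2-en-1-one, racemic | COC1=C(OC)C(O)C1=O | intermediate
13 | 4-chloro-2,3-dimethoxycyclobut-2-en-1-one, racemic | COC1=C(OC)C(Cl)C1=O | intermediate
14 | 2,3-dimethoxycyclobut-2-en-1-one carrying at C4 the ring B dienyl group of 10 through C4a; ring B stereocenters unchanged, both epimers at cyclobutenone C4 | COc1ccc([C@@H]2C=C(C3C(=O)C(OC)=C3OC)C=C(CO[Si](C)(C)C(C)(C)C)[C@H]2CO[Si](C)(C)C(C)(C)C)cc1OC | intermediate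
15 | 2,3-dimethoxybuta-1,3-dien-1-one (vinylketene) carrying the ring B dienyl group on C4, ketene carbon chain and dienyl group cis on the C3=C4 bond | COc1ccc([C@@H]2C=C(/C=C(OC)\C(OC)=C=O)C=C(CO[Si](C)(C)C(C)(C)C)[C@H]2CO[Si](C)(C)C(C)(C)C)cc1OC | intermediate
16 | 2,3-bis{[(tert-butyldimethylsilyl)oxy]methyl}-1-(3,4-dimethoxyphenyl)-6,7-dimethoxy-1,8a-dihydronaphthalen-8(2H)-one (target numbering), C1 and C2 as in 10, both epimers at C8a | COc1ccc([C@@H]2C3C(=O)C(OC)=C(OC)C=C3C=C(CO[Si](C)(C)C(C)(C)C)[C@H]2CO[Si](C)(C)C(C)(C)C)cc1OC | intermediate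
17 | (1R,2S)-2,3-bis{[(tert-butyldimethylsilyl)oxy]methyl}-1-(3,4-dimethoxyphenyl)-6,7-dimethoxy-1,2-dihydronaphthalen-8-ol (target numbering) | COc1ccc([C@@H]2c3c(cc(OC)c(OC)c3O)C=C(CO[Si](C)(C)C(C)(C)C)[C@H]2CO[Si](C)(C)C(C)(C)C)cc1OC | intermediate
18 | (1R,2S)-2,3-bis{[(tert-butyldimethylsilyl)oxy]methyl}-1-(3,4-dimethoxyphenyl)-6,7,8-trimethoxy-1,2-dihydronaphthalene | COc1ccc([C@@H]2c3c(cc(OC)c(OC)c3OC)C=C(CO[Si](C)(C)C(C)(C)C)[C@H]2CO[Si](C)(C)C(C)(C)C)cc1OC | intermediate
19 | [(1R,2S)-1-(3,4-dimethoxyphenyl)-6,7,8-trimethoxy-1,2-dihydronaphthalene-2,3-diyl]dimethanol (CNP0274357.1) | COc1ccc([C@@H]2c3c(cc(OC)c(OC)c3OC)C=C(CO)[C@H]2CO)cc1OC | target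

## Step count and risks

Total: 12 steps. Longest linear sequence: 10 steps (steps 1–7, 10, 11, 12); steps 8 and 9 form the two-step branch to the chloride.

**Step 10 (key step).** The coupling may be outrun by ionization of the chloride with loss of a methoxy group, transmetalation at the dienyl tin may be slow, and hydrogen shifts or oxidative aromatization of the cyclohexadiene may compete with ring opening and closure. The fallback makes the C4a–C5 bond by carbonyl addition and removes the extra oxygen afterwards. Stannane 10 would be transmetalated with MeLi (THF, −78 °C) to the dienyllithium F1, which adds to one carbonyl of dimethyl squarate 11; trapping the alkoxide with TBSOTf should give the 4-dienyl-4-silyloxycyclobutenone F2. Heating in toluene at reflux should bring about the same 4π opening and 6π closure and give the C8 phenol with a silyloxy group on C5 F3. Methylation (MeI, K2CO3, acetone) would give the C8 methyl ether F4, K2CO3 in MeOH should cleave only the aryl silyl ether to the C5 phenol F5, and PhNTf2 with Et3N would give the C5 aryl triflate F6. Reduction with Pd(OAc)2, dppf, HCO2H and Et3N in DMF at 70 °C replaces the triflate by hydrogen and comes back to the route at compound 18.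

**Step 2.** The ester-substituted diene may react too slowly with the iminium ion, the enol ether may be lost by protodesilylation before or after ring closure (which would erase the regiochemical information needed in step 5), or facial selectivity may be poor. The fallback carries the chirality on a covalent auxiliary. Diene 2 would be combined with the cinnamoyl imide (4R)-4-benzyl-3-[(2E)-3-(3,4-dimethoxyphenyl)prop-2-enoyl]-1,3-oxazolidin-2-one F7, made from (E)-3,4-dimethoxycinnamoyl chloride and lithiated (R)-4-benzyloxazolidin-2-one, under Et2AlCl in CH2Cl2 at −40 °C. The chelated s-cis imide should be attacked on the face away from the benzyl group, which is the re face of the aryl-bearing carbon, to give the cyclohexene imide adduct F8. LiBH4 in THF/MeOH would then reduce imide and ester together and release the auxiliary, coming back to the route at compound 5.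

**Step 9.** The chloride may not survive its formation or handling, because ionization at C4 is assisted by the C2 methoxy group and leads on to the cyclobutenedione. The fallback replaces the chloride by an allylic ester. Alcohol 12 would be converted with ClCO2Me and pyridine (CH2Cl2, 0 °C) to methyl 2,3-dimethoxy-4-oxocyclobut-2-en-1-yl carbonate F9. Under the catalyst of step 10, ionization of the carbonate by zerovalent palladium with loss of CO2 should give the same cyclobutenylpalladium species as its methoxide, which transmetalates with stannane 10 without added halide. The sequence then runs through 14, 15 and 16 and comes back to the route at compound 17.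

## Further compounds

F1 | step 10 | dienyllithium from 10 (SnMe3 on C4a replaced by Li) | COc1ccc([C@@H]2C=C([Li])C=C(CO[Si](C)(C)C(C)(C)C)[C@H]2CO[Si](C)(C)C(C)(C)C)cc1OC
F2 | step 10 | 4-[(tert-butyldimethylsilyl)oxy]-2,3-dimethoxycyclobut-2-en-1-one carrying the ring B dienyl group on C4, both C4 epimers | COc1ccc([C@@H]2C=C(C3(O[Si](C)(C)C(C)(C)C)C(=O)C(OC)=C3OC)C=C(CO[Si](C)(C)C(C)(C)C)[C@H]2CO[Si](C)(C)C(C)(C)C)cc1OC
F3 | step 10 | analogue of 17 with a tert-butyldimethylsilyloxy group on C5 (C8 phenol) | COc1ccc([C@@H]2c3c(c(O[Si](C)(C)C(C)(C)C)c(OC)c(OC)c3O)C=C(CO[Si](C)(C)C(C)(C)C)[C@H]2CO[Si](C)(C)C(C)(C)C)cc1OC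
F4 | step 10 | analogue of 18 with a tert-butyldimethylsilyloxy group on C5 | COc1ccc([C@@H]2c3c(c(O[Si](C)(C)C(C)(C)C)c(OC)c(OC)c3OC)C=C(CO[Si](C)(C)C(C)(C)C)[C@H]2CO[Si](C)(C)C(C)(C)C)cc1OC
F5 | step 10 | analogue of 18 with a hydroxy group on C5 | COc1ccc([C@@H]2c3c(c(O)c(OC)c(OC)c3OC)C=C(CO[Si](C)(C)C(C)(C)C)[C@H]2CO[Si](C)(C)C(C)(C)C)cc1OC
F6 | step 10 | analogue of 18 with a trifluoromethanesulfonyloxy group on C5 | COc1ccc([C@@H]2c3c(c(OS(=O)(=O)C(F)(F)F)c(OC)c(OC)c3OC)C=C(CO[Si](C)(C)C(C)(C)C)[C@H]2CO[Si](C)(C)C(C)(C)C)cc1OC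
F7 | step 2 | (4R)-4-benzyl-3-[(2E)-3-(3,4-dimethoxyphenyl)prop-2-enoyl]-1,3-oxazolidin-2-one | COc1ccc(/C=C/C(=O)N2[C@H](Cc3ccccc3)COC2=O)cc1OC
F8 | step 2 | analogue of 4 with the formyl group replaced by the [(4R)-4-benzyl-2-oxo-1,3-oxazolidin-3-yl]carbonyl group, ring configuration as in 4 | COc1ccc([C@@H]2CC(O[Si](C)(C)C(C)(C)C)=CC(C(=O)OC)[C@H]2C(=O)N3[C@H](Cc4ccccc4)COC3=O)cc1OC
F9 | step 9 | methyl 2,3-dimethoxy-4-oxocyclobut-2-en-1-yl carbonate, racemic | COC(=O)OC1C(=O)C(OC)=C1OC
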